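**Retrosynthetic overview**

1. Locants used in the text follow the carbocycle: C1 (isopropyl-bearing ether carbon), C2=C3, C4 (methyl carbinol), C6 (ketone), C8 (CHMe), C11 (formate carbon), C12 (methyl-bearing ether carbon), C13 and C14 (the two CH2 groups of the oxolane).
2. Target ⇒ (formylation, desilylation) bicyclic silyl ether 20 ⇒ acyclic iodohydrin–diene 19. One operation forms C13–C14, which closes the 14-membered carbocycle C1–C14, and then O–C1, which closes the oxolane O–C1–C14–C13–C12 across it.
3. Enabling feature: C12 carries both the CH2 (C13) that becomes the radical and the hydroxyl that lies 1,5 to C1 once C13–C14 exists. C14=C1–C2=C3 is a diene whose allyl unit ends at C1. C12 and C4 carry no hydrogen. The ten-carbon bridge C2–C11 can span the oxolane only cis, so C1 follows from C12.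
4. 19 ⇒ epoxide 18 ⇒ vinyl iodide 14 + 2-bromo-3-methylbut-1-ene (C1, C14, isopropyl; Negishi) ⇒ keto aldehyde 13 ⇒ methyl ketone 7 + methyl pyruvate (C3, C4; bis(oxazoline)–copper Mukaiyama aldol sets C4).
5. 7 ⇒ (S)-citronellal (C6–C13 with the C8 stereocentre; C5 by Wittig, unmasked by Wacker oxidation). C11 comes from Shi epoxidation and C12 from a matched Sharpless epoxidation. Ring order: carbocycle, then oxolane, both in step 14.

Key step: step 14

Remark: the (S,S)-tBu-box–Cu(OTf)2 catalyst is taken to deliver the enol silane to the si face of the pyruvate ketone (C4 = S), as with other enol silanes; if the sense were opposite, the (R,R)-ligand would be used.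

**Route**

Step 1
Reactants: 1 (S)-citronellal
Product: 2 (4S)-4,8-dimethylnona-1,7-diene
Conditions: Ph3PCH3Br, KOtBu, THF, 0 to 25 °C
Reagents that add atoms: methyltriphenylphosphonium bromide C[P+](c1ccccc1)(c1ccccc1)c1ccccc1.[Br-]
Why: Wittig methylenation of the aldehyde is routine, the β-stereocentre C8 cannot epimerize, and the new vinyl group (C5=C6) is a latent methyl ketone that is inert to the epoxidation chemistry that follows.

Step 2
Reactants: 2 (4S)-4,8-dimethylnona-1,7-diene
Product: 3 (3R)-2,2-dimethyl-3-[(3S)-3-methylhex-5-en-1-yl]oxirane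
Conditions: D-fructose-derived Shi ketone (1,2:4,5-di-O-isopropylidene-β-D-erythro-hexo-2,3-diulo-2,6-pyranose, 30 mol%), KHSO5 (as Oxone, 2KHSO5·KHSO4·K2SO4), K2CO3, Bu4NHSO4, MeCN/dimethoxymethane/aq. borate buffer, 0 °C
Reagents that add atoms: potassium peroxymonosulfate [K+].[O-]S(=O)(=O)OO
Why: Shi epoxidation with the chiral dioxirane should take the electron-rich trisubstituted alkene far faster than the monosubstituted one and, through the spiro transition state, set C11 as R under catalyst control.

Step 3
Reactants: 3 (3R)-2,2-dimethyl-3-[(3S)-3-methylhex-5-en-1-yl]oxirane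
Product: 4 (3R,6S)-2,6-dimethylnona-1,8-dien-3-ol
Conditions: Al(OiPr)3 (2 equiv), toluene, 110 °C
Reagents that add atoms: none
Why: In this aluminium isopropoxide-promoted epoxide-to-allylic-alcohol isomerization the Lewis acid breaks the tertiary C12–O bond and a methyl proton is lost, so the C11–O bond and its configuration are untouched and the C12=C13 methylene is created.

Step 4
Reactants: 4 (3R,6S)-2,6-dimethylnona-1,8-dien-3-ol
Product: 5 (1R,4S)-4-methyl-1-[(2S)-2-methyloxiran-2-yl]hept-6-en-1-ol
Conditions: Ti(OiPr)4 (10 mol%), D-(−)-diisopropyl tartrate (12 mol%), tBuOOH, 4 Å molecular sieves, CH2Cl2, −20 °C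
Reagents that add atoms: tert-butyl hydroperoxide CC(C)(C)OO
Why: In this Sharpless epoxidation of a secondary allylic alcohol the (R)-carbinol is the fast-reacting (matched) enantiomer with the D-tartrate, so the titanium-bound peroxide should give the erythro (11R,12S) epoxy alcohol, which fixes C12; any C11 epimer left from step 2 should react slowly and be removed.

Step 5
Reactants: 5 (1R,4S)-4-methyl-1-[(2S)-2-methyloxiran-2-yl]hept-6-en-1-ol
Product: 6 tert-butyldimethylsilyl ether of 5
Conditions: TBSOTf, 2,6-lutidine, CH2Cl2, −78 °C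
Reagents that add atoms: tert-butyldimethylsilyl triflate CC(C)(C)[Si](C)(C)OS(=O)(=O)C(F)(F)F
Why: Silylation with the silyl triflate masks the hindered C11 hydroxyl, which would otherwise be oxidized in step 10 and compete with the C12 hydroxyl in step 14.

Step 6
Reactants: 6 tert-butyldimethylsilyl ether of 5
Product: 7 (4S,7R)-7-[(tert-butyldimethylsilyl)oxy]-4-methyl-7-[(2S)-2-methyloxiran-2-yl]heptan-2-one
Conditions: PdCl2 (10 mol%), Cu(OAc)2 (20 mol%), O2 (1 atm), N,N-dimethylacetamide/H2O 7:1, 25 °C
Reagents that add atoms: water O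
Why: Tsuji–Wacker oxidation by Markovnikov hydroxypalladation of the only remaining alkene should unveil the methyl ketone (C5–C6), and the acetate-buffered variant is mild enough for the epoxide and the silyl ether.

Step 7
Reactants: 7 (4S,7R)-7-[(tert-butyldimethylsilyl)oxy]-4-methyl-7-[(2S)-2-methyloxiran-2-yl]heptan-2-one
Product: 8 kinetic 2-(trimethylsilyloxy)alk-1-ene (enol silane) of 7
Conditions: LiN(iPr)2, Me3SiCl, THF, −78 °C
Reagents that add atoms: chlorotrimethylsilane C[Si](C)(C)Cl
Why: Kinetic deprotonation with the hindered lithium amide should take the methyl protons (C5) and not the β-branched C7 methylene, and O-silylation gives the terminal enol silane.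

Step 8
Reactants: 8 kinetic enol silane of 7; 9 methyl pyruvate
Product: 11 methyl (2S,6S,9R)-9-[(tert-butyldimethylsilyl)oxy]-2-hydroxy-2,6-dimethyl-9-[(2S)-2-methyloxiran-2-yl]-4-oxononanoate, via trimethylsilyl ether 10 (not isolated)
Conditions: Cu(OTf)2 (10 mol%), (S,S)-tBu-box [2,2'-(propane-2,2-diyl)bis((4S)-4-tert-butyl-4,5-dihydrooxazole), 11 mol%], THF, −78 °C; then TBAF, AcOH, THF, 0 °C
Reagents that add atoms: none
Why: In this bis(oxazoline)–copper-catalysed Mukaiyama aldol addition the pyruvate chelates the divalent copper and exposes its si face, so the C4 tertiary carbinol should form as the S isomer under catalyst control irrespective of the remote centres, and buffered fluoride then removes only the O–SiMe3 group.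

Step 9
Reactants: 11 methyl (2S,6S,9R)-9-[(tert-butyldimethylsilyl)oxy]-2-hydroxy-2,6-dimethyl-9-[(2S)-2-methyloxiran-2-yl]-4-oxononanoate
Product: 12 (2S,6S,9R)-9-[(tert-butyldimethylsilyl)oxy]-2,6-dimethyl-9-[(2S)-2-methyloxiran-2-yl]nonane-1,2,4-triol (both C4 epimers)
Conditions: LiBH4, THF/MeOH, 0 °C
Reagents that add atoms: none
Why: Borohydride reduction takes the hydroxyl-activated ester and the ketone but should leave the hindered 2,2-disubstituted epoxide and the silyl ether, which avoids a selective ester-to-aldehyde reduction next to a ketone.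

Step 10
Reactants: 12 (2S,6S,9R)-9-[(tert-butyldimethylsilyl)oxy]-2,6-dimethyl-9-[(2S)-2-methyloxiran-2-yl]nonane-1,2,4-triol
Product: 13 (2S,6S,9R)-9-[(tert-butyldimethylsilyl)oxy]-2-hydroxy-2,6-dimethyl-9-[(2S)-2-methyloxiran-2-yl]-4-oxononanal
Conditions: Dess–Martin periodinane, NaHCO3, CH2Cl2, 0 to 25 °C
Reagents that add atoms: none
Why: Dess–Martin oxidation converts the primary and the secondary alcohol to aldehyde and ketone while the tertiary alcohol cannot react, and C4 bears no hydrogen, so the α-hydroxy aldehyde cannot epimerize.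

Step 11
Reactants: 13 (2S,6S,9R)-9-[(tert-butyldimethylsilyl)oxy]-2-hydroxy-2,6-dimethyl-9-[(2S)-2-methyloxiran-2-yl]-4-oxononanal
Product: 14 (1E,3S,7S,10R)-10-[(tert-butyldimethylsilyl)oxy]-3-hydroxy-1-iodo-3,7-dimethyl-10-[(2S)-2-methyloxiran-2-yl]dec-1-en-5-one
Conditions: CrCl2 (8 equiv), CHI3 (3 equiv), THF, 0 °C
Reagents that add atoms: iodoform IC(I)I
Why: In the Takai iodo-olefination the geminal dichromium reagent adds to aldehydes but not to ketones and should give the E-vinyl iodide (C2=C3), all the more with an α-quaternary aldehyde.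

Step 12
Reactants: 14 (1E,3S,7S,10R)-10-[(tert-butyldimethylsilyl)oxy]-3-hydroxy-1-iodo-3,7-dimethyl-10-[(2S)-2-methyloxiran-2-yl]dec-1-en-5-one; 15 2-bromo-3-methylbut-1-ene
Product: 18 (3E,5S,9S,12R)-12-[(tert-butyldimethylsilyl)oxy]-5-hydroxy-5,9-dimethyl-12-[(2S)-2-methyloxiran-2-yl]-2-(propan-2-yl)dodeca-1,3-dien-7-one, via alkenyllithium 16 (not isolated), via alkenylzinc chloride 17 (not isolated)
Conditions: 15, tBuLi (2 equiv), Et2O, −78 °C; ZnCl2, THF, −78 to 0 °C; then 14, Pd(PPh3)4 (5 mol%), THF, 25 °C
Reagents that add atoms: none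
Why: Negishi coupling of an alkenyl iodide with an alkenylzinc halide should proceed with retention of the E geometry at room temperature under neutral conditions that the β-hydroxy ketone, the epoxide and the free tertiary alcohol tolerate.

Step 13
Reactants: 18 (3E,5S,9S,12R)-12-[(tert-butyldimethylsilyl)oxy]-5-hydroxy-5,9-dimethyl-12-[(2S)-2-methyloxiran-2-yl]-2-(propan-2-yl)dodeca-1,3-dien-7-one
Product: 19 (2R,3R,6S,10S,11E)-3-[(tert-butyldimethylsilyl)oxy]-2,10-dihydroxy-1-iodo-2,6,10-trimethyl-13-(propan-2-yl)tetradeca-11,13-dien-8-one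
Conditions: LiI, AcOH, THF, 0 to 25 °C
Reagents that add atoms: lithium iodide [Li+].[I-]
Why: In this halohydrin formation iodide buffered by acetic acid should open the epoxide by SN2 attack at the unhindered CH2 (C13), so the C12–O bond and the C12 arrangement are retained (the descriptor changes only because CH2I outranks C11) and the tertiary hydroxyl is set free next to the radical precursor.

Step 14
Reactants: 19 (2R,3R,6S,10S,11E)-3-[(tert-butyldimethylsilyl)oxy]-2,10-dihydroxy-1-iodo-2,6,10-trimethyl-13-(propan-2-yl)tetradeca-11,13-dien-8-one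
Product: 20 (1S,2R,5S,9S,10E,12S)-2-[(tert-butyldimethylsilyl)oxy]-9-hydroxy-1,5,9-trimethyl-12-(propan-2-yl)-15-oxabicyclo[10.2.1]pentadec-10-en-7-one
Conditions: Pd(PPh3)4 (10 mol%), 2,4,6-collidine (3 equiv), 1,4-dioxane (1 mM), blue LEDs (450 nm), 25 °C
Reagents that add atoms: none
Why: Proposed new method: photoexcited zerovalent palladium should abstract the iodine atom of 19 to give the primary C13 radical and a monovalent palladium iodide; the radical adds to the unsubstituted diene terminus C14 (14-endo-trig closure of the carbocycle C1–C14), the allyl radical spread over C1–C3 is captured as an allyl complex of divalent palladium, and the C12 hydroxyl attacks C1 anti to the metal (5-exo closure of the oxolane O–C1–C14–C13–C12), which returns zerovalent palladium while collidine takes up HI. The closest known reaction type is the light-driven palladium-catalysed interrupted radical Heck/allylic substitution that joins unactivated alkyl halides, 1,3-dienes and heteroatom nucleophiles, together with radical macrocyclizations of ω-iodoalkyl polyenes; neither has been shown as a macrocyclizing carboetherification with a tertiary alcohol. The new stereocentre C1 is controlled by C12 through topology, because the ten-carbon bridge C2–C11 can span the oxolane only when C2 and C11 are cis, and reversible ionization of the allylic ether by palladium should funnel any other isomer to this one; C4, C8, C11 and C12 are untouched and the E geometry of C2=C3 is kept because C4 sits syn on the allyl unit. The step needs addition at C14 and not at C3 (C3 is shielded by the quaternary C4), C–O formation at C1 and not at C3 (five- against seven-membered ring) by the C12 and not the C4 hydroxyl (which could only give a 2,5-dihydrofuran after syn–anti isomerization), and ring closure faster than 1,5-hydrogen transfer or β-elimination; the substrate secures this because C12 and C4 bear no hydrogen, the C11 hydroxyl is silylated, the weak pyridine base does not re-close the iodohydrin to the epoxide, and the run is made at high dilution.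

Step 15
Reactants: 20 (1S,2R,5S,9S,10E,12S)-2-[(tert-butyldimethylsilyl)oxy]-9-hydroxy-1,5,9-trimethyl-12-(propan-2-yl)-15-oxabicyclo[10.2.1]pentadec-10-en-7-one
Product: 21 (1S,2R,5S,9S,10E,12S)-2,9-dihydroxy-1,5,9-trimethyl-12-(propan-2-yl)-15-oxabicyclo[10.2.1]pentadec-10-en-7-one
Conditions: HF·pyridine, pyridine, THF, 0 to 25 °C
Reagents that add atoms: none
Why: Fluoride-mediated desilylation under pyridine buffering should free the C11 hydroxyl without ionizing the tertiary allylic ether or the tertiary allylic alcohol.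

Step 16
Reactants: 21 (1S,2R,5S,9S,10E,12S)-2,9-dihydroxy-1,5,9-trimethyl-12-(propan-2-yl)-15-oxabicyclo[10.2.1]pentadec-10-en-7-one
Product: 22 (1S,2R,5S,9S,10E,12S)-9-hydroxy-1,5,9-trimethyl-7-oxo-12-(propan-2-yl)-15-oxabicyclo[10.2.1]pentadec-10-en-2-yl formate
Conditions: HCO2H, DCC, DMAP (cat.), CH2Cl2, 0 °C
Reagents that add atoms: formic acid OC=O
Why: Steglich-type formylation should acylate the secondary C11 hydroxyl much faster than the hindered tertiary C4 hydroxyl, which completes the target.

**Compound list**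

1 | (S)-citronellal, (3S)-3,7-dimethyloct-6-enal | O=CC[C@@H](C)CCC=C(C)C | starting material
2 | (4S)-4,8-dimethylnona-1,7-diene | C=CC[C@@H](C)CCC=C(C)C | intermediate
3 | (3R)-2,2-dimethyl-3-[(3S)-3-methylhex-5-en-1-yl]oxirane | C=CC[C@@H](C)CC[C@H]1OC1(C)C | intermediate
4 | (3R,6S)-2,6-dimethylnona-1,8-dien-3-ol | C=CC[C@@H](C)CC[C@@H](O)C(C)=C | intermediate
5 | (1R,4S)-4-methyl-1-[(2S)-2-methyloxiran-2-yl]hept-6-en-1-ol | C=CC[C@@H](C)CC[C@@H](O)[C@]1(C)CO1 | intermediate
6 | tert-butyldimethyl{[(1R,4S)-4-methyl-1-[(2S)-2-methyloxiran-2-yl]hept-6-en-1-yl]oxy}silane | C=CC[C@@H](C)CC[C@@H](O[Si](C)(C)C(C)(C)C)[C@]1(C)CO1 | intermediate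
7 | (4S,7R)-7-[(tert-butyldimethylsilyl)oxy]-4-methyl-7-[(2S)-2-methyloxiran-2-yl]heptan-2-one | CC(=O)C[C@@H](C)CC[C@@H](O[Si](C)(C)C(C)(C)C)[C@]1(C)CO1 | intermediate
8 | kinetic enol silane of 7, (4S,7R)-7-[(tert-butyldimethylsilyl)oxy]-4-methyl-7-[(2S)-2-methyloxiran-2-yl]-2-(trimethylsilyloxy)hept-1-ene | C=C(O[Si](C)(C)C)C[C@@H](C)CC[C@@H](O[Si](C)(C)C(C)(C)C)[C@]1(C)CO1 | intermediate
9 | methyl pyruvate | COC(=O)C(C)=O | starting material
10 | 2-O-trimethylsilyl ether of 11 | COC(=O)[C@@](C)(O[Si](C)(C)C)CC(=O)C[C@@H](C)CC[C@@H](O[Si](C)(C)C(C)(C)C)[C@]1(C)CO1 | intermediate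
11 | methyl (2S,6S,9R)-9-[(tert-butyldimethylsilyl)oxy]-2-hydroxy-2,6-dimethyl-9-[(2S)-2-methyloxiran-2-yl]-4-oxononanoate | COC(=O)[C@@](C)(O)CC(=O)C[C@@H](C)CC[C@@H](O[Si](C)(C)C(C)(C)C)[C@]1(C)CO1 | intermediate
12 | (2S,6S,9R)-9-[(tert-butyldimethylsilyl)oxy]-2,6-dimethyl-9-[(2S)-2-methyloxiran-2-yl]nonane-1,2,4-triol, both C4 epimers | OC[C@@](C)(O)CC(O)C[C@@H](C)CC[C@@H](O[Si](C)(C)C(C)(C)C)[C@]1(C)CO1 | intermediate
13 | (2S,6S,9R)-9-[(tert-butyldimethylsilyl)oxy]-2-hydroxy-2,6-dimethyl-9-[(2S)-2-methyloxiran-2-yl]-4-oxononanal | O=C[C@@](C)(O)CC(=O)C[C@@H](C)CC[C@@H](O[Si](C)(C)C(C)(C)C)[C@]1(C)CO1 | intermediate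
14 | (1E,3S,7S,10R)-10-[(tert-butyldimethylsilyl)oxy]-3-hydroxy-1-iodo-3,7-dimethyl-10-[(2S)-2-methyloxiran-2-yl]dec-1-en-5-one | I/C=C/[C@@](C)(O)CC(=O)C[C@@H](C)CC[C@@H](O[Si](C)(C)C(C)(C)C)[C@]1(C)CO1 | intermediate
15 | 2-bromo-3-methylbut-1-ene | C=C(Br)C(C)C | starting material
16 | (3-methylbut-1-en-2-yl)lithium | [Li]C(=C)C(C)C | intermediate
17 | chloro(3-methylbut-1-en-2-yl)zinc | Cl[Zn]C(=C)C(C)C | intermediate
18 | (3E,5S,9S,12R)-12-[(tert-butyldimethylsilyl)oxy]-5-hydroxy-5,9-dimethyl-12-[(2S)-2-methyloxiran-2-yl]-2-(propan-2-yl)dodeca-1,3-dien-7-one | CC(C)C(=C)/C=C/[C@@](C)(O)CC(=O)C[C@@H](C)CC[C@@H](O[Si](C)(C)C(C)(C)C)[C@]1(C)CO1 | intermediate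
19 | (2R,3R,6S,10S,11E)-3-[(tert-butyldimethylsilyl)oxy]-2,10-dihydroxy-1-iodo-2,6,10-trimethyl-13-(propan-2-yl)tetradeca-11,13-dien-8-one | CC(C)C(=C)/C=C/[C@@](C)(O)CC(=O)C[C@@H](C)CC[C@@H](O[Si](C)(C)C(C)(C)C)[C@@](C)(O)CI | intermediate
20 | (1S,2R,5S,9S,10E,12S)-2-[(tert-butyldimethylsilyl)oxy]-9-hydroxy-1,5,9-trimethyl-12-(propan-2-yl)-15-oxabicyclo[10.2.1]pentadec-10-en-7-one | CC(C)[C@]12/C=C/[C@@](C)(O)CC(=O)C[C@@H](C)CC[C@@H](O[Si](C)(C)C(C)(C)C)[C@](C)(CC1)O2 | intermediate
21 | (1S,2R,5S,9S,10E,12S)-2,9-dihydroxy-1,5,9-trimethyl-12-(propan-2-yl)-15-oxabicyclo[10.2.1]pentadec-10-en-7-one | CC(C)[C@]12/C=C/[C@@](C)(O)CC(=O)C[C@@H](C)CC[C@@H](O)[C@](C)(CC1)O2 | intermediate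
22 | (1S,2R,5S,9S,10E,12S)-9-hydroxy-1,5,9-trimethyl-7-oxo-12-(propan-2-yl)-15-oxabicyclo[10.2.1]pentadec-10-en-2-yl formate | CC(C)[C@]12/C=C/[C@@](C)(O)CC(=O)C[C@@H](C)CC[C@@H](OC=O)[C@](C)(CC1)O2 | target

**Step count and risks**

Total step count: 16. Longest linear sequence: 16 steps, from (S)-citronellal 1 to 22.

Steps most likely to fail:

1. Step 14 (Proposed new method). The C13 radical may be consumed before it reaches C14, by 1,5-hydrogen transfer from C9 or by β-hydroxide loss from the alkylpalladium. The allylpalladium may also lose a β-hydrogen faster than the hindered tertiary hydroxyl attacks C1. The fallback uses known reactions and separates C–C from C–O bond formation; it sets out from 19 and comes back at 20. A tin hydride radical macrocyclization (Bu3SnH by syringe pump, AIBN, benzene, 80 °C, 1 mM) should close C13–C14 and, after hydrogen transfer to the less hindered allyl terminus C3, give the 14-membered carbocyclic alkene F1 with a trisubstituted C1=C2 bond. Phenylselenoetherification (N-(phenylseleno)phthalimide, cat. camphorsulfonic acid, CH2Cl2, −78 °C) then closes the oxolane by 5-exo, Markovnikov attack of the C12 hydroxyl on C1, again only in the cis-bridged sense, to give the C2 selenide F2. Oxidation (H2O2, pyridine, 0 °C) and selenoxide syn-elimination, which can only go toward C3 because C1 has no hydrogen, re-form the E C2=C3 bond and give 20.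

2. Step 8. The silyl triflate that shuttles the silyl group in the Mukaiyama cycle may open or rearrange the 2,2-disubstituted epoxide, and face discrimination may be weak with an aliphatic enol silane. The fallback sets out from methyl ketone 7 and comes back at 11. It is an amine-catalysed direct aldol addition of 7 to methyl pyruvate 9 through the less substituted enamine (a proline-derived amide or a primary–tertiary diamine salt, DMSO, 0 to 25 °C; the catalyst enantiomer that gives the S carbinol is chosen on a model ketone). It needs neither the enol silane 8 nor a Lewis acid and makes no new compound (F0).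

3. Step 11. The chromium halides may open the epoxide, the β-hydroxy ketone may undergo retro-aldol cleavage, and addition to the hindered α-hydroxy aldehyde may be slow. The fallback sets out from 13 and comes back at 18, without chromium or organozinc reagents. Wittig methylenation (Ph3P=CH2, THF, −78 °C), which takes the aldehyde before the ketone, gives the vinyl carbinol F3. A Heck reaction with 15 (Pd(OAc)2, P(o-tol)3, Et3N, MeCN, 60 °C) inserts at the terminal carbon and, because C4 has no hydrogen, eliminates only toward C2 to give the E-diene 18.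

Further compounds
F1 | step 14 | 14-membered carbocycle from 19 with a C1(isopropyl)=C2 double bond (E/Z mixture) and C3H2, configurations at C4, C8, C11 and C12 as in 19 | CC(C)C1=CC[C@@](C)(O)CC(=O)C[C@@H](C)CC[C@@H](O[Si](C)(C)C(C)(C)C)[C@@](C)(O)CC1
F2 | step 14 | 20 with C2–C3 saturated and a phenylselanyl group on C2 (configuration at C2 not defined) | CC(C)[C@]12C([Se]c3ccccc3)C[C@@](C)(O)CC(=O)C[C@@H](C)CC[C@@H](O[Si](C)(C)C(C)(C)C)[C@](C)(CC1)O2
F0 | step 8 | none | none
F3 | step 11 | (3S,7S,10R)-10-[(tert-butyldimethylsilyl)oxy]-3-hydroxy-3,7-dimethyl-10-[(2S)-2-methyloxiran-2-yl]dec-1-en-5-one | C=C[C@@](C)(O)CC(=O)C[C@@H](C)CC[C@@H](O[Si](C)(C)C(C)(C)C)[C@]1(C)CO1
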